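**Plan**

Labels: unit A is the guaiacyl ring on the carbinol C7A, unit B the arene on the lactone α-CH2 (C7B), unit C the arene of the dihydrobenzofuran on the lactone β-CH2 (C7C), unit D the guaiacyl ring on C7D; C7, C8 and C9 are the side-chain carbons of each unit.
Cuts: C7B–C8B (lactone enolate benzylation) separates bromide 30 (units A and B) from lactone 16 (units C and D); in 16 the lactone C9B–O bond and C8C–C8B (imide alkylation with a bromoacetate), then C4C–O–C7D and C5C–C8D (oxidative coupling of two feruloyl imides 7); in 30, C7A–C8A (anti-aldol) and C5B–C8A (aryl–CH2 bond by Pd coupling).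
Enabling feature: ring C, ring D, the dihydrofuran joining them (O on C4C, C7D, C8D, C5C) and the chain C7C–C8C–C9C together are one ferulate dimer linked 8–5 and 4-O–7 at the acid oxidation level, so two molecules of 7 give this half in one oxidation.
Forward order: the dihydrofuran ring closes first (step 4), the lactone ring second (step 8), fragment 30 is joined at C8B (step 19), and two deprotections finish.
Stereochemistry: C8D from the oxazolidinone in the radical coupling and C7D from the trans-selective ring closure; C8C from auxiliary-directed enolate alkylation (step 7); C8B trans to C8C by substrate control (step 19); C7A and C8A from an auxiliary-controlled magnesium anti-aldol (step 14).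

Key step: step 4

Assumption: the (R)-4-benzyl auxiliary is taken to steer the C8–C5 coupling to the ring configuration drawn for 9 (2R,3R in 9, which is C7D (R), C8D (S) in the target); this sense must be confirmed on the first batch.
Assumption: methyl 3-bromo-4-hydroxy-5-methoxybenzoate (17) is bought; it is otherwise one bromination (Br2, AcOH) from methyl vanillate.

**Route**

Step 1
Reactants: 1 (E)-ferulic acid
Product: 3 (E)-4-O-(tert-butyldimethylsilyl)ferulic acid, via silyl ester 2 (not isolated)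
Conditions: TBSCl (2.5 equiv), imidazole, DMF, rt; then AcOH–THF–H2O (3:1:1), rt
Reagents that add atoms: tert-butyldimethylsilyl chloride, CC(C)(C)[Si](C)(C)Cl
Why: Silylation of phenol and acid followed by selective hydrolysis of the far more labile silyl ester is standard silyl ether protection and leaves the aryl silyl ether in place.

Step 2
Reactants: 3 (E)-4-O-(tert-butyldimethylsilyl)ferulic acid; 4 (R)-4-benzyl-1,3-oxazolidin-2-one
Product: 6 (R)-4-benzyl-3-[(E)-4-O-(tert-butyldimethylsilyl)feruloyl]-1,3-oxazolidin-2-one, via mixed pivalic anhydride 5 (not isolated)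
Conditions: t-BuCOCl, Et3N, THF, −20 °C; then 4, LiCl, rt
Reagents that add atoms: none
Why: Mixed-anhydride activation with LiCl-assisted N-acylation is the standard mild route to N-enoyl oxazolidinones, the oxazolidinone attacking the unhindered cinnamoyl carbonyl of the anhydride.

Step 3
Reactants: 6 (R)-4-benzyl-3-[(E)-4-O-(tert-butyldimethylsilyl)feruloyl]-1,3-oxazolidin-2-one
Product: 7 (R)-4-benzyl-3-[(E)-feruloyl]-1,3-oxazolidin-2-one
Conditions: Bu4NF, AcOH, THF, 0 °C
Reagents that add atoms: none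
Why: Fluoride desilylation of an aryl silyl ether is fast at 0 °C, and the acetic acid buffer keeps the medium from attacking the base-sensitive enoyl imide.

Step 4
Reactants: 7 (R)-4-benzyl-3-[(E)-feruloyl]-1,3-oxazolidin-2-one (two molecules)
Product: 9 (2R,3R)-trans-2-(4-hydroxy-3-methoxyphenyl)-7-methoxy-2,3-dihydro-1-benzofuran bearing at C3 a carbonyl on N3 of (R)-4-benzyl-oxazolidin-2-one and at C5 an (E)-CH=CH–C(=O) chain on N3 of a second (R)-4-benzyl-oxazolidin-2-one, via quinone methide 8 (not isolated)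
Conditions: Ag2O (0.6 equiv per 7), CH2Cl2, rt, dark, N2
Reagents that add atoms: none
Why: Monovalent silver (Ag2O) oxidises 7 to a phenoxy radical with spin density at C5 and at C8 of the enoyl chain; C8 of one radical bonds to C5 of a second, the ring C cyclohexadienone tautomerises back to the phenol, and the other half is left as quinone methide 8. The C4C phenol oxygen then adds to the quinone methide carbon C7D in a 5-exo-trig conjugate (oxa-Michael) addition that closes the dihydrofuran and restores ring D as a phenol. The closest known reaction type is the Ag2O- or peroxidase-mediated β-5 (8–5) dehydrodimerisation of ferulate esters and of chiral ferulic amides and imides to trans-2-aryl-2,3-dihydrobenzofuran-3-carboxylic acid derivatives. C8D is fixed in the radical C–C bond formation, where the 4-benzyl group of the oxazolidinone on the s-cis enoyl imide is expected to screen one face of C8, and C7D is fixed in the ring closure, which is reversible through 8 and should settle on the more stable 2,3-trans ring. The step needs 8–5 coupling in preference to 8–8 and 8–O–4 coupling, which the free C5 position ortho to the phenol and the acyl-conjugated C8 radical of a ferulic acyl derivative favour, and it needs one ring configuration, which the two auxiliaries make separable from the isomer with the mirror-image ring because the pair are diastereomers.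

Step 5
Reactants: 9 trans-dihydrobenzofuran bis-imide with the enoyl chain
Product: 10 the same bis-imide with the C5 chain saturated (CH2CH2C(=O)–auxiliary)
Conditions: H2 (1 atm), 10% Pd/C, EtOAc, rt
Reagents that add atoms: none
Why: Catalytic hydrogenation saturates the disubstituted enoyl C=C, while the cyclic benzylic aryl ether and the C-benzyl groups of the auxiliaries are not hydrogenolysed under neutral atmospheric-pressure conditions.

Step 6
Reactants: 10 saturated bis-imide with the free ring D phenol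
Product: 11 ring D O-benzyl ether of 10
Conditions: BnBr, K2CO3, acetone, 50 °C
Reagents that add atoms: benzyl bromide, BrCc1ccccc1
Why: Williamson etherification of the only phenol with a carbonate base that is too weak to enolise either imide.

Step 7
Reactants: 11 ring D O-benzyl saturated bis-imide
Product: 13 tert-butyl (3S)-4-[(R)-4-benzyl-2-oxooxazolidin-3-yl]-4-oxo-3-(arylmethyl)butanoate, the aryl group being the dihydrobenzofuran of 11 (C8C alkylated), via sodium enolate 12 (not isolated)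
Conditions: NaN(SiMe3)2 (1.05 equiv), THF, −78 °C; then BrCH2CO2t-Bu, −78 to −40 °C
Reagents that add atoms: tert-butyl bromoacetate, CC(C)(C)OC(=O)CBr
Why: Evans asymmetric alkylation: the amide base forms the chelated Z-enolate of the unhindered 3-arylpropanoyl imide (the α-aryl, α-branched C8D–H is held in the imide plane by 1,3-allylic strain and is kinetically much less acidic), and the bromoacetate enters opposite the auxiliary benzyl group, setting C8C as (S).

Step 8
Reactants: 13 C8C-alkylated bis-imide tert-butyl ester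
Product: 15 (4S)-4-{[(2R,3S)-2-(4-benzyloxy-3-methoxyphenyl)-3-(hydroxymethyl)-7-methoxy-2,3-dihydro-1-benzofuran-5-yl]methyl}oxolan-2-one, via hydroxy ester 14 (not isolated)
Conditions: LiBH4, MeOH, THF, 0 °C; then p-TsOH·H2O (cat.), CH2Cl2, rt
Reagents that add atoms: none
Why: LiBH4 reductively cleaves both N-acyl oxazolidinones to the primary alcohols C9C and C9D faster than it attacks the tert-butyl ester, and acid-catalysed transesterification of the γ-hydroxy ester then closes the γ-butyrolactone (5-exo-trig acyl substitution) without touching any stereocentre.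

Step 9
Reactants: 15 hydroxy lactone
Product: 16 C9D tert-butyldimethylsilyl ether of 15
Conditions: TBSCl, imidazole, DMF, rt
Reagents that add atoms: tert-butyldimethylsilyl chloride, CC(C)(C)[Si](C)(C)Cl
Why: Silylation of the primary alcohol removes the only acidic O–H before the lactone enolate is made.

Step 10
Reactants: 17 methyl 3-bromo-4-hydroxy-5-methoxybenzoate
Product: 18 methyl 4-(benzyloxy)-3-bromo-5-methoxybenzoate
Conditions: BnBr, K2CO3, DMF, 50 °C
Reagents that add atoms: benzyl bromide, BrCc1ccccc1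
Why: Williamson etherification of an acidic, ester-activated phenol.

Step 11
Reactants: 18 methyl 4-(benzyloxy)-3-bromo-5-methoxybenzoate
Product: 19 methyl 4-(benzyloxy)-3-(2-tert-butoxy-2-oxoethyl)-5-methoxybenzoate
Conditions: BrZnCH2CO2t-Bu (1.5 equiv; from BrCH2CO2t-Bu and Zn dust, THF), Pd2(dba)3 (2.5 mol %), XPhos (6 mol %), THF, 60 °C
Reagents that add atoms: (2-tert-butoxy-2-oxoethyl)zinc bromide, CC(C)(C)OC(=O)C[Zn]Br
Why: Negishi-type α-arylation of a Reformatsky zinc enolate: zerovalent palladium inserts into the aryl bromide, transmetallation and reductive elimination form the aryl–CH2 bond (C5B–C8A), and the neutral zinc enolate tolerates the methyl benzoate.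

Step 12
Reactants: 19 methyl 4-(benzyloxy)-3-(2-tert-butoxy-2-oxoethyl)-5-methoxybenzoate
Product: 20 [2-(benzyloxy)-3-methoxy-5-(methoxycarbonyl)phenyl]acetic acid
Conditions: CF3CO2H, CH2Cl2, 0 °C to rt
Reagents that add atoms: none
Why: Acidolysis of the tert-butyl ester with loss of isobutene leaves the methyl ester and the aryl benzyl ether untouched.

Step 13
Reactants: 20 [2-(benzyloxy)-3-methoxy-5-(methoxycarbonyl)phenyl]acetic acid; 21 (S)-4-benzyl-1,3-oxazolidin-2-one
Product: 23 methyl 4-(benzyloxy)-3-methoxy-5-{2-[(S)-4-benzyl-2-oxooxazolidin-3-yl]-2-oxoethyl}benzoate, via mixed pivalic anhydride 22 (not isolated)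
Conditions: t-BuCOCl, Et3N, THF, −20 °C; then 21, LiCl, rt
Reagents that add atoms: none
Why: The same mixed-anhydride N-acylation as in step 2, mild enough to avoid ketene formation from the arylacetic acid.

Step 14
Reactants: 23 (S)-configured arylacetyl imide; 24 4-(benzyloxy)-3-methoxybenzaldehyde
Product: 26 (4S)-4-benzyl-3-[(2R,3S)-3-(4-benzyloxy-3-methoxyphenyl)-2-(2-benzyloxy-3-methoxy-5-methoxycarbonylphenyl)-3-hydroxypropanoyl]-1,3-oxazolidin-2-one, via trimethylsilyl ether 25 (not isolated)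
Conditions: MgCl2 (20 mol %), Et3N, Me3SiCl, EtOAc, rt; then CF3CO2H (cat.), MeOH, rt
Reagents that add atoms: none
Why: Magnesium-halide-catalysed direct anti-aldol of an N-acyl oxazolidinone: soft enolisation gives the chelated Z-enolate, which adds to the aldehyde through a boat transition state on the face opposite the auxiliary benzyl group, setting C8A and C7A anti, while silylation turns the magnesium over and blocks retro-aldol before acidic methanolysis frees the alcohol.

Step 15
Reactants: 26 anti-aldol imide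
Product: 27 methyl 4-(benzyloxy)-3-[(1S,2S)-1-(4-benzyloxy-3-methoxyphenyl)-1,3-dihydroxypropan-2-yl]-5-methoxybenzoate
Conditions: LiBH4, MeOH (1 equiv), THF, 0 °C
Reagents that add atoms: none
Why: Reductive cleavage of the N-acyl oxazolidinone gives the 1,3-diol and returns the auxiliary, the electron-rich methyl benzoate being much less electrophilic and expected to survive at 0 °C.

Step 16
Reactants: 27 1,3-diol methyl ester
Product: 28 bis(tert-butyldimethylsilyl) ether of 27 (C7A–O and C9A–O silylated)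
Conditions: TBSOTf, 2,6-lutidine, CH2Cl2, −78 to 0 °C
Reagents that add atoms: tert-butyldimethylsilyl triflate, CC(C)(C)[Si](C)(C)OS(=O)(=O)C(F)(F)F
Why: Silyl triflate silylation protects both alcohols, including the hindered secondary benzylic one.

Step 17
Reactants: 28 bis-silyl ether methyl ester
Product: 29 {4-(benzyloxy)-3-[(1S,2S)-1-(4-benzyloxy-3-methoxyphenyl)-1,3-bis(tert-butyldimethylsilyloxy)propan-2-yl]-5-methoxyphenyl}methanol
Conditions: i-Bu2AlH, CH2Cl2, −78 °C; aq. potassium sodium tartrate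
Reagents that add atoms: none
Why: Aluminium hydride reduction of the aromatic ester gives the benzylic alcohol (C7B) and leaves silyl and benzyl ethers alone.

Step 18
Reactants: 29 benzylic alcohol
Product: 30 the corresponding benzylic bromide (CH2Br at C7B)
Conditions: CBr4, PPh3, CH2Cl2, 0 °C
Reagents that add atoms: carbon tetrabromide, BrC(Br)(Br)Br
Why: The Appel reaction converts the primary benzylic alcohol to the bromide under neutral conditions, with no acid to ionise the benzylic silyl ether.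

Step 19
Reactants: 16 silyl ether lactone; 30 benzylic bromide
Product: 32 fully protected target (three silyl ethers at C7A–O, C9A–O and C9D–O; benzyl ethers on the phenols of rings A, B and D), trans-(3S,4S)-lactone, via lithium enolate 31 (not isolated)
Conditions: LiN(SiMe3)2 (1.1 equiv), THF, −78 °C; then 30, DMPU, −78 to −30 °C
Reagents that add atoms: none
Why: Alkylation of the lithium enolate of a β-substituted γ-butyrolactone with a benzylic bromide occurs anti to the β-arylmethyl group, the classical route to trans-α,β-dibenzylbutyrolactones, and sets C8B as (S).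

Step 20
Reactants: 32 fully protected target
Product: 33 tri-O-benzyl target (three alcohols free, three phenols benzylated)
Conditions: HF·pyridine, pyridine, THF, 0 °C to rt
Reagents that add atoms: none
Why: Pyridine-buffered fluoride desilylation frees the three alcohols without epimerising the lactone, and with the phenols still benzylated no quinone methide can form at C7A.

Step 21
Reactants: 33 tri-O-benzyl target
Product: 34 CNP0186558.3, (3S,4S)-3-{4-hydroxy-3-[(1S,2S)-1,3-dihydroxy-1-(4-hydroxy-3-methoxyphenyl)propan-2-yl]-5-methoxybenzyl}-4-{[(2R,3S)-2-(4-hydroxy-3-methoxyphenyl)-3-(hydroxymethyl)-7-methoxy-2,3-dihydro-1-benzofuran-5-yl]methyl}oxolan-2-one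
Conditions: H2 (1 atm), 10% Pd/C, EtOAc–EtOH, rt
Reagents that add atoms: none
Why: Hydrogenolysis of aryl benzyl ethers under neutral conditions is much faster than cleavage of the benzylic C7A–OH or the cyclic C7D–O bond, so the reaction is stopped when the three benzyl groups are gone.

**Compound list**

1 | (E)-ferulic acid | COc1cc(/C=C/C(=O)O)ccc1O | starting material
2 | tert-butyldimethylsilyl (E)-4-O-(tert-butyldimethylsilyl)ferulate | COc1cc(/C=C/C(=O)O[Si](C)(C)C(C)(C)C)ccc1O[Si](C)(C)C(C)(C)C | intermediate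
3 | (E)-4-O-(tert-butyldimethylsilyl)ferulic acid | COc1cc(/C=C/C(=O)O)ccc1O[Si](C)(C)C(C)(C)C | intermediate
4 | (R)-4-benzyl-1,3-oxazolidin-2-one | O=C1N[C@H](Cc2ccccc2)CO1 | starting material
5 | mixed anhydride of 3 with pivalic acid | COc1cc(/C=C/C(=O)OC(=O)C(C)(C)C)ccc1O[Si](C)(C)C(C)(C)C | intermediate
6 | (R)-4-benzyl-3-[(E)-4-O-(tert-butyldimethylsilyl)feruloyl]-1,3-oxazolidin-2-one | COc1cc(/C=C/C(=O)N2C(=O)OC[C@H]2Cc2ccccc2)ccc1O[Si](C)(C)C(C)(C)C | intermediate
7 | (R)-4-benzyl-3-[(E)-feruloyl]-1,3-oxazolidin-2-one | COc1cc(/C=C/C(=O)N2C(=O)OC[C@H]2Cc2ccccc2)ccc1O | intermediate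
8 | 8–5-coupled quinone methide (C8D–C5C bond formed, ring C a phenol, unit D a 2-methoxy-p-quinone methide, both imides in place) | COC1=CC(=C[C@H](C(=O)N2C(=O)OC[C@H]2Cc2ccccc2)c2cc(/C=C/C(=O)N3C(=O)OC[C@H]3Cc3ccccc3)cc(OC)c2O)C=CC1=O | intermediate
9 | (2R,3R)-trans-dihydrobenzofuran bis-imide with (E)-enoyl imide chain at C5 and free ring D phenol | O=C(/C=C/c1cc(OC)c2c(c1)[C@@H](C(=O)N1C(=O)OC[C@H]1Cc1ccccc1)[C@H](c1ccc(O)c(OC)c1)O2)N1C(=O)OC[C@H]1Cc1ccccc1 | intermediate
10 | bis-imide with saturated 3-arylpropanoyl chain, free ring D phenol | O=C(CCc1cc(OC)c2c(c1)[C@@H](C(=O)N1C(=O)OC[C@H]1Cc1ccccc1)[C@H](c1ccc(O)c(OC)c1)O2)N1C(=O)OC[C@H]1Cc1ccccc1 | intermediate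
11 | ring D O-benzyl ether of 10 | O=C(CCc1cc(OC)c2c(c1)[C@@H](C(=O)N1C(=O)OC[C@H]1Cc1ccccc1)[C@H](c1ccc(OCc3ccccc3)c(OC)c1)O2)N1C(=O)OC[C@H]1Cc1ccccc1 | intermediate
12 | sodium Z-enolate of the 3-arylpropanoyl imide of 11 | [Na+].[O-]/C(=C\Cc1cc(OC)c2c(c1)[C@@H](C(=O)N1C(=O)OC[C@H]1Cc1ccccc1)[C@H](c1ccc(OCc3ccccc3)c(OC)c1)O2)N1C(=O)OC[C@H]1Cc1ccccc1 | intermediate
13 | tert-butyl (3S)-4-[(R)-4-benzyl-2-oxooxazolidin-3-yl]-4-oxo-3-(arylmethyl)butanoate, aryl group as in 11 | O=C(N1C(=O)OC[C@H]1Cc1ccccc1)[C@H](CC(=O)OC(C)(C)C)Cc1cc(OC)c2c(c1)[C@@H](C(=O)N1C(=O)OC[C@H]1Cc1ccccc1)[C@H](c1ccc(OCc3ccccc3)c(OC)c1)O2 | intermediate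
14 | tert-butyl (3S)-4-[(2R,3S)-2-(4-benzyloxy-3-methoxyphenyl)-3-(hydroxymethyl)-7-methoxy-2,3-dihydro-1-benzofuran-5-yl]-3-(hydroxymethyl)butanoate | OC[C@H](CC(=O)OC(C)(C)C)Cc1cc(OC)c2c(c1)[C@@H](CO)[C@H](c1ccc(OCc3ccccc3)c(OC)c1)O2 | intermediate
15 | (4S)-4-{[(2R,3S)-2-(4-benzyloxy-3-methoxyphenyl)-3-(hydroxymethyl)-7-methoxy-2,3-dihydro-1-benzofuran-5-yl]methyl}oxolan-2-one | O=C1C[C@H](Cc2cc(OC)c3c(c2)[C@@H](CO)[C@H](c2ccc(OCc4ccccc4)c(OC)c2)O3)CO1 | intermediate
16 | C9D tert-butyldimethylsilyl ether of 15 | O=C1C[C@H](Cc2cc(OC)c3c(c2)[C@@H](CO[Si](C)(C)C(C)(C)C)[C@H](c2ccc(OCc4ccccc4)c(OC)c2)O3)CO1 | intermediate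
17 | methyl 3-bromo-4-hydroxy-5-methoxybenzoate | COC(=O)c1cc(Br)c(O)c(OC)c1 | starting material
18 | methyl 4-(benzyloxy)-3-bromo-5-methoxybenzoate | COC(=O)c1cc(Br)c(OCc2ccccc2)c(OC)c1 | intermediate
19 | methyl 4-(benzyloxy)-3-(2-tert-butoxy-2-oxoethyl)-5-methoxybenzoate | COC(=O)c1cc(CC(=O)OC(C)(C)C)c(OCc2ccccc2)c(OC)c1 | intermediate
20 | [2-(benzyloxy)-3-methoxy-5-(methoxycarbonyl)phenyl]acetic acid | COC(=O)c1cc(CC(=O)O)c(OCc2ccccc2)c(OC)c1 | intermediate
21 | (S)-4-benzyl-1,3-oxazolidin-2-one | O=C1N[C@@H](Cc2ccccc2)CO1 | starting material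
22 | mixed anhydride of 20 with pivalic acid | COC(=O)c1cc(CC(=O)OC(=O)C(C)(C)C)c(OCc2ccccc2)c(OC)c1 | intermediate
23 | methyl 4-(benzyloxy)-3-methoxy-5-{2-[(S)-4-benzyl-2-oxooxazolidin-3-yl]-2-oxoethyl}benzoate | COC(=O)c1cc(CC(=O)N2C(=O)OC[C@@H]2Cc2ccccc2)c(OCc2ccccc2)c(OC)c1 | intermediate
24 | 4-(benzyloxy)-3-methoxybenzaldehyde | COc1cc(C=O)ccc1OCc1ccccc1 | starting material
25 | trimethylsilyl ether of anti-aldol 26 | COc1cc([C@@H](O[Si](C)(C)C)[C@H](C(=O)N2C(=O)OC[C@@H]2Cc2ccccc2)c2cc(C(=O)OC)cc(OC)c2OCc2ccccc2)ccc1OCc1ccccc1 | intermediate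
26 | (4S)-4-benzyl-3-[(2R,3S)-3-(4-benzyloxy-3-methoxyphenyl)-2-(2-benzyloxy-3-methoxy-5-methoxycarbonylphenyl)-3-hydroxypropanoyl]-1,3-oxazolidin-2-one | COc1cc([C@@H](O)[C@H](C(=O)N2C(=O)OC[C@@H]2Cc2ccccc2)c2cc(C(=O)OC)cc(OC)c2OCc2ccccc2)ccc1OCc1ccccc1 | intermediate
27 | methyl 4-(benzyloxy)-3-[(1S,2S)-1-(4-benzyloxy-3-methoxyphenyl)-1,3-dihydroxypropan-2-yl]-5-methoxybenzoate | COc1cc([C@@H](O)[C@H](CO)c2cc(C(=O)OC)cc(OC)c2OCc2ccccc2)ccc1OCc1ccccc1 | intermediate
28 | bis(tert-butyldimethylsilyl) ether of 27 | COc1cc([C@@H](O[Si](C)(C)C(C)(C)C)[C@H](CO[Si](C)(C)C(C)(C)C)c2cc(C(=O)OC)cc(OC)c2OCc2ccccc2)ccc1OCc1ccccc1 | intermediate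
29 | {4-(benzyloxy)-3-[(1S,2S)-1-(4-benzyloxy-3-methoxyphenyl)-1,3-bis(tert-butyldimethylsilyloxy)propan-2-yl]-5-methoxyphenyl}methanol | COc1cc([C@@H](O[Si](C)(C)C(C)(C)C)[C@H](CO[Si](C)(C)C(C)(C)C)c2cc(CO)cc(OC)c2OCc2ccccc2)ccc1OCc1ccccc1 | intermediate
30 | benzylic bromide corresponding to 29 | COc1cc([C@@H](O[Si](C)(C)C(C)(C)C)[C@H](CO[Si](C)(C)C(C)(C)C)c2cc(CBr)cc(OC)c2OCc2ccccc2)ccc1OCc1ccccc1 | intermediate
31 | lithium enolate of lactone 16 | [Li+].[O-]C1=C[C@H](Cc2cc(OC)c3c(c2)[C@@H](CO[Si](C)(C)C(C)(C)C)[C@H](c2ccc(OCc4ccccc4)c(OC)c2)O3)CO1 | intermediate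
32 | fully protected target (three silyl ethers, three benzyl ethers) | COc1cc([C@@H](O[Si](C)(C)C(C)(C)C)[C@H](CO[Si](C)(C)C(C)(C)C)c2cc(C[C@@H]3C(=O)OC[C@H]3Cc3cc(OC)c4c(c3)[C@@H](CO[Si](C)(C)C(C)(C)C)[C@H](c3ccc(OCc5ccccc5)c(OC)c3)O4)cc(OC)c2OCc2ccccc2)ccc1OCc1ccccc1 | intermediate
33 | tri-O-benzyl target | COc1cc([C@@H](O)[C@H](CO)c2cc(C[C@@H]3C(=O)OC[C@H]3Cc3cc(OC)c4c(c3)[C@@H](CO)[C@H](c3ccc(OCc5ccccc5)c(OC)c3)O4)cc(OC)c2OCc2ccccc2)ccc1OCc1ccccc1 | intermediate
34 | CNP0186558.3 | COc1cc([C@@H](O)[C@H](CO)c2cc(C[C@@H]3C(=O)OC[C@H]3Cc3cc(OC)c4c(c3)[C@@H](CO)[C@H](c3ccc(O)c(OC)c3)O4)cc(OC)c2O)ccc1O | target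

**Step count and risks**

Total step count: 21. Longest linear sequence: 12 steps (steps 1–9, then 19–21; the branch 10–18, then 19–21, is equally long).

Step 4 (key step). What may go wrong: the auxiliary sits several bonds from C8 and may screen the wrong face, so that the isomer with the mirror-image dihydrobenzofuran predominates. Competing 8–8 and 8–O–4 coupling and re-oxidation of the product phenol may also lower the yield. Fallback, which uncouples the auxiliary for the coupling from the auxiliary for the alkylation: it sets out from acid 3 and the (S)-oxazolidinone 21. Mixed-anhydride acylation as in step 2 should give the (S)-configured silyl ether imide F1, and buffered fluoride the (S)-feruloyl imide F2. Ag2O coupling should then give the bis-(S)-imide dihydrobenzofuran F3 with the ring configuration of the target. Hydrogenation (H2, Pd/C) gives the saturated bis-imide F4 and benzylation (BnBr, K2CO3) the benzyl ether F5. LiOH/H2O2 (1 equiv, THF–H2O, 0 °C) should hydrolyse only the unhindered 3-arylpropanoyl imide, giving the chain acid F6. Acylation of (R)-oxazolidinone 4 (t-BuCOCl, Et3N, then 4, LiCl) places the correct auxiliary on the chain in the mixed bis-imide F7. Alkylation as in step 7 gives the tert-butyl ester F8 with C8C (S). LiBH4 followed by p-TsOH (step 8 conditions) removes both auxiliaries and returns to the route at hydroxy lactone 15 by way of 14.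

Step 7. What may go wrong: proton transfer at C8D (benzylic and α to the second imide) may compete with enolisation of the chain imide, and the resulting enolate would expel the C4C aryloxide and open the dihydrofuran. Fallback, which takes the C8D carbonyl to the alcohol level before any enolate is made: it sets out from bis-imide 11. LiOH/H2O2 (1 equiv, 0 °C) should cleave the unhindered chain imide selectively to the acid F9. LiBH4 then reduces the remaining hindered imide, the lithium carboxylate being inert, to the hydroxy acid F10. TBSCl/imidazole gives the silyl ether silyl ester F11, and K2CO3 in aqueous MeOH hydrolyses its silyl ester to the silyl ether acid F12. Mixed-anhydride acylation of 4 as in step 2 gives the mono-imide F13, whose only enolisable site is C8C. NaN(SiMe3)2 and BrCH2CO2t-Bu give the alkylated imide F14. LiBH4 gives the hydroxy ester F15, and catalytic pyridinium p-toluenesulfonate in CH2Cl2 lactonises it to silyl ether lactone 16, where the route is rejoined.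

Step 14. What may go wrong: the ortho-benzyloxy group on the enolate aryl ring may join the magnesium chelate, and the electron-rich aldehyde adds slowly, so that anti/syn and facial selectivity erode or the adduct reverts before it is silylated. Fallback, which replaces the chelated oxazolidinone enolate by a thioimide enolate reacting through a non-chelated transition state: it sets out from acid 20. DCC/DMAP coupling with commercial (R)-4-benzyl-1,3-thiazolidine-2-thione gives the N-acyl thiazolidinethione F16. MgBr2·OEt2 (10 mol %), Et3N and Me3SiCl in EtOAc with aldehyde 24 should give the silylated anti-adduct F17; this auxiliary class reacts through the opposite enolate face, hence the (R) auxiliary for the same (2R,3S) adduct. Acidic methanolysis gives the anti-aldol F18, and LiBH4 removes the auxiliary and returns to the route at diol 27.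

**Further compounds**

F1 | step 4 | (S)-4-benzyl-3-[(E)-4-O-(tert-butyldimethylsilyl)feruloyl]-1,3-oxazolidin-2-one | COc1cc(/C=C/C(=O)N2C(=O)OC[C@@H]2Cc2ccccc2)ccc1O[Si](C)(C)C(C)(C)C
F2 | step 4 | (S)-4-benzyl-3-[(E)-feruloyl]-1,3-oxazolidin-2-one | COc1cc(/C=C/C(=O)N2C(=O)OC[C@@H]2Cc2ccccc2)ccc1O
F3 | step 4 | (2R,3R)-trans-dihydrobenzofuran bis-imide carrying two (S)-auxiliaries, enoyl chain, free phenol | O=C(/C=C/c1cc(OC)c2c(c1)[C@@H](C(=O)N1C(=O)OC[C@@H]1Cc1ccccc1)[C@H](c1ccc(O)c(OC)c1)O2)N1C(=O)OC[C@@H]1Cc1ccccc1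
F4 | step 4 | saturated bis-(S)-imide, free phenol | O=C(CCc1cc(OC)c2c(c1)[C@@H](C(=O)N1C(=O)OC[C@@H]1Cc1ccccc1)[C@H](c1ccc(O)c(OC)c1)O2)N1C(=O)OC[C@@H]1Cc1ccccc1
F5 | step 4 | ring D O-benzyl saturated bis-(S)-imide | O=C(CCc1cc(OC)c2c(c1)[C@@H](C(=O)N1C(=O)OC[C@@H]1Cc1ccccc1)[C@H](c1ccc(OCc3ccccc3)c(OC)c1)O2)N1C(=O)OC[C@@H]1Cc1ccccc1
F6 | step 4 | chain acid with the (S)-imide retained at C9D | OC(=O)CCc1cc(OC)c2c(c1)[C@@H](C(=O)N1C(=O)OC[C@@H]1Cc1ccccc1)[C@H](c1ccc(OCc3ccccc3)c(OC)c1)O2
F7 | step 4 | mixed bis-imide, (R)-auxiliary on the chain and (S)-auxiliary at C9D | O=C(CCc1cc(OC)c2c(c1)[C@@H](C(=O)N1C(=O)OC[C@@H]1Cc1ccccc1)[C@H](c1ccc(OCc3ccccc3)c(OC)c1)O2)N1C(=O)OC[C@H]1Cc1ccccc1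
F8 | step 4 | mixed bis-imide alkylated at C8C with CH2CO2t-Bu, C8C (S) | O=C(N1C(=O)OC[C@H]1Cc1ccccc1)[C@H](CC(=O)OC(C)(C)C)Cc1cc(OC)c2c(c1)[C@@H](C(=O)N1C(=O)OC[C@@H]1Cc1ccccc1)[C@H](c1ccc(OCc3ccccc3)c(OC)c1)O2
F9 | step 7 | chain acid with the (R)-imide retained at C9D | OC(=O)CCc1cc(OC)c2c(c1)[C@@H](C(=O)N1C(=O)OC[C@H]1Cc1ccccc1)[C@H](c1ccc(OCc3ccccc3)c(OC)c1)O2
F10 | step 7 | 3-[(2R,3S)-2-(4-benzyloxy-3-methoxyphenyl)-3-(hydroxymethyl)-7-methoxy-2,3-dihydro-1-benzofuran-5-yl]propanoic acid | OC(=O)CCc1cc(OC)c2c(c1)[C@@H](CO)[C@H](c1ccc(OCc3ccccc3)c(OC)c1)O2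
F11 | step 7 | silyl ether silyl ester of F10 | CC(C)(C)[Si](C)(C)OC(=O)CCc1cc(OC)c2c(c1)[C@@H](CO[Si](C)(C)C(C)(C)C)[C@H](c1ccc(OCc3ccccc3)c(OC)c1)O2
F12 | step 7 | C9D silyl ether of hydroxy acid F10 | OC(=O)CCc1cc(OC)c2c(c1)[C@@H](CO[Si](C)(C)C(C)(C)C)[C@H](c1ccc(OCc3ccccc3)c(OC)c1)O2
F13 | step 7 | (R)-oxazolidinone imide of F12 | O=C(CCc1cc(OC)c2c(c1)[C@@H](CO[Si](C)(C)C(C)(C)C)[C@H](c1ccc(OCc3ccccc3)c(OC)c1)O2)N1C(=O)OC[C@H]1Cc1ccccc1
F14 | step 7 | F13 alkylated at C8C with CH2CO2t-Bu, C8C (S) | O=C(N1C(=O)OC[C@H]1Cc1ccccc1)[C@H](CC(=O)OC(C)(C)C)Cc1cc(OC)c2c(c1)[C@@H](CO[Si](C)(C)C(C)(C)C)[C@H](c1ccc(OCc3ccccc3)c(OC)c1)O2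
F15 | step 7 | tert-butyl (3S)-3-(hydroxymethyl)-4-aryl-butanoate with C9D silyl ether | OC[C@H](CC(=O)OC(C)(C)C)Cc1cc(OC)c2c(c1)[C@@H](CO[Si](C)(C)C(C)(C)C)[C@H](c1ccc(OCc3ccccc3)c(OC)c1)O2
F16 | step 14 | methyl 4-(benzyloxy)-3-methoxy-5-{2-[(R)-4-benzyl-2-thioxothiazolidin-3-yl]-2-oxoethyl}benzoate | COC(=O)c1cc(CC(=O)N2C(=S)SC[C@H]2Cc2ccccc2)c(OCc2ccccc2)c(OC)c1
F17 | step 14 | trimethylsilyl ether of the (2R,3S)-anti-aldol thiazolidinethione adduct | COc1cc([C@@H](O[Si](C)(C)C)[C@H](C(=O)N2C(=S)SC[C@H]2Cc2ccccc2)c2cc(C(=O)OC)cc(OC)c2OCc2ccccc2)ccc1OCc1ccccc1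
F18 | step 14 | (2R,3S)-anti-aldol adduct on the (R)-thiazolidinethione | COc1cc([C@@H](O)[C@H](C(=O)N2C(=S)SC[C@H]2Cc2ccccc2)c2cc(C(=O)OC)cc(OC)c2OCc2ccccc2)ccc1OCc1ccccc1
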